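## Analysis of the target

The target 25 is a cyclobutane in which every ring carbon is a stereocentre. C1 and C3 each carry a carbonyl group bound to the nitrogen of a 5,6-dihydropyridin-2(1H)-one, and C2 and C4 each carry a 3,4,5-trimethoxyphenyl group. The stereodescriptors place the two aryl groups on one face and the two acyl groups on the other, so every pair of neighbours is trans and each 1,3-pair is cis. The molecule has two mirror planes (through C1/C3 and through C2/C4) and is achiral, so no absolute stereocontrol is needed and chiral intermediates can be racemic. The sensitive groups are the two N-acyl enoyl lactams (acyl donors, Michael acceptors, reducible C=C), the acidic hydrogens at C1 and C3, and the electron-rich arenes, which limit strong oxidants and make benzylic leaving groups prone to ionisation. The difficulty is to close a strained ring between hindered benzylic carbons with the head-to-tail pattern and with the aryl groups cis; a [2+2] dimerisation of the cinnamoyl monomer has no built-in control over either point. The all-trans arrangement is the thermodynamic minimum, so a centre next to a carbonyl can be corrected by equilibration, but C2 and C4 cannot, and their cis relationship must be built kinetically. The strategy rests on C1: it is a carboxyl-bearing carbon flanked by the benzylic carbons C2 and C4, so with a second ester it is a malonate carbon that can bridge the two ends of a C2–C3–C4 1,3-dielectrophile, provided C3 carries its carboxyl in a masked, non-acidifying form.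

## Retrosynthetic reasoning

**Imide bonds.** The first cut is at the two exocyclic N–C(=O) bonds of 25, giving the all-trans diacid 21 and two molecules of lactam 22. These are the most labile bonds of the target, and the enoyl lactam would not survive alkoxide, hot chloride or hydrogenation, so it is attached last. The forward step activates 21 as the bis(acid chloride) 23 and acylates two equivalents of the lithium lactamate 24 on nitrogen. Because the all-trans arrangement is the most stable one, C1 and C3 are not endangered.

**Carboxyl at C3.** The C3 carboxyl of 21 is traced back through the hydroxymethyl acid 20 to the benzyl ether 19. No skeletal bond is cut; the point is the oxidation level of this carbon during ring formation. An ester at C3 would put an acidic hydrogen β to both leaving groups of the ring-closing step and invite elimination, whereas a benzyloxymethyl group does not acidify C3–H. It is unmasked by hydrogenolysis and oxidation once all strongly basic steps are over.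

**Carboxyl at C1.** The single carboxyl at C1 of 19 goes back through the monoesters 18 and 17 to the geminal diester 16. Adding the second ester makes C1 a malonate carbon. In the forward direction one ester is removed by dealkoxycarbonylation, which leaves C1 as the epimer mixture 17. The remaining ester sits between two cis aryl groups, so enolate equilibration should drive it to 18, trans to both, before saponification to 19. The ring closure therefore need not control C1.

**Ring bonds C1–C2 and C1–C4 (key disconnection).** Both bonds of 16 end at the doubly activated C1, so the synthon there is the 1,1-dinucleophile 13, used as its sodium salt 14. The C2–C3–C4 unit becomes a 1,3-dielectrophile with a leaving group on each benzylic carbon, chosen as the cyclic sulfate 12. This cut removes the ring and turns cyclobutane stereochemistry into acyclic stereochemistry. Because 12 is meso, attack at either end is equivalent. Each substitution inverts, so the all-cis arrangement of 12 becomes cis aryl groups trans to the benzyloxymethyl group in 16. The forward reaction has to achieve an SN2 opening at a secondary benzylic carbon and then a 4-exo-tet closure of the ring-opened sulfate 15, both ahead of elimination and ionisation.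

**Sulfur–oxygen bonds.** The cyclic sulfate 12 comes from the meso syn,syn diol 10 through the cyclic sulfite 11. Tying both hydroxyls into one ring activates them without breaking a C–O bond, so the stereotriad is transferred unchanged. The second leaving group, a sulfate monoester, appears only after the first substitution.

**Carbinol C–H bond and aldol C–C bond.** The syn,syn triad of 10 holds a 1,3-syn and a 1,2-syn relationship. The 1,3-syn relationship is set by chelate-controlled reduction of the β-hydroxy ketone 8 through the boron chelate 9. The 1,2-syn relationship is set by the aldol union of ketone 4, as its Z-boron enolate 6, with aldehyde 5 through the aldolate 7. Both aryl groups thus come from simple trimethoxyphenyl building blocks, and since 10 is meso, racemic 8 is sufficient.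

**Bond to the masked carboxyl carbon.** Ketone 4 is cut between its α-carbon and the benzyloxymethyl carbon, leading to the enolate 3 of methyl ketone 1 and the chloromethyl ether 2. This brings in the future C3 carboxyl carbon already protected and at the alcohol oxidation level.

## Alternatives that were turned down

**Alternative 1:** Both ring-to-aryl bonds are cut, back to a preformed ring, methyl trans-3-(quinolin-8-ylcarbamoyl)cyclobutane-1-carboxylate A2.
- Forward key step: a divalent palladium catalyst with a silver carboxylate as iodide scavenger, directed by the bidentate quinolin-8-yl amide, arylates the two methylene C–H bonds cis to the amide with 5-iodo-1,2,3-trimethoxybenzene A3. This gives A1, with the amide cis to both aryl groups and the ester trans.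
- For it: the ring is bought and not made, two C–C bonds form in one operation, directed arylation of cyclobutane carboxamides is an established reaction type, and the palladacycle guarantees cis aryl groups. It would probably need six or seven steps against eleven here, so on step count and precedent it is the stronger plan.
- Against it: in A1 the amide-bearing carbon has the wrong configuration and must be inverted next to a secondary amide whose N–H is deprotonated first. The hindered amide must then be cleaved by forcing hydrolysis or N-activation. The second arylation, beside the first aryl group and with a bulky electron-rich iodide, should be slower than the first and may give mono- and diarylated mixtures. Stoichiometric silver and palladium are consumed.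
- In its place the chosen route offers cheap reagents only, no auxiliary to attach and remove, and a C2–C3–C4 configuration taken from an aldol/reduction triad and transferred by two inversions; the one centre corrected afterwards is an ordinary ester.

**Alternative 2:** The two bonds from one aryl-bearing ring carbon to its two carboxyl-bearing neighbours are cut.
- Forward key step: the benzylic ylide A6 adds to the strained double bond of dimethyl 3-(3,4,5-trimethoxyphenyl)cycloprop-1-ene-1,2-dicarboxylate A5, and the cyclopropyl ester enolate displaces the sulfonium group at the benzylic carbon. This closes the bicyclo[1.1.0]butane A4, whose four peripheral bonds are the target ring; reductive cleavage of the central bond would give the 1,3-diester.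
- For it: the route is very short, the exo,exo aryl groups map onto the cis aryl groups of 25, and both carboxyl centres could be equilibrated afterwards.
- Against it: A5 is a doubly activated, 3-monosubstituted cyclopropene, prone to ene dimerisation and polymerisation, and itself needs a diazo-based preparation. The ylide annulation to a bicyclobutane has no close precedent and must build a ring system far more strained than cyclobutane by a 3-exo-tet closure. A4 carries donor aryl and acceptor ester groups around the central bond and is set up for opening to a butadiene. The selective hydrogenolysis of that bond is a second untested step.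
- Compared with it, the chosen route uses only known reaction types and concentrates its uncertainty in one ring closure.

**Alternative 3:** One ring bond between a carboxyl-bearing and an aryl-bearing carbon is cut; in the precursor pyrrolidine A8 this bond is bridged by NH.
- Forward key step: an iodonitrene from a hydroxy(tosyloxy)iodoarene and an ammonia source aminates the ring nitrogen, the 1,1-diazene loses nitrogen, and the 1,4-biradical collapses to the cyclobutane A7.
- For it: the pyrrolidine comes in one step from an azomethine ylide and a cinnamate, which fixes the head-to-tail pattern, and the contraction is a known reaction type. The whole route might take five or six steps, shorter than the chosen one.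
- Against it: the cycloaddition gives 2,5-cis pyrrolidines, and only the exo adduct A8 has cis aryl groups, whereas endo adducts are the usual outcome. A stereoretentive contraction of A8 leaves one ester cis to both aryl groups, so A7 is reached only after a further equilibration. The biradical is stabilised at both ends (benzylic and α-ester), which favours bond rotation and β-scission to two alkenes. A trivalent iodine oxidant meets a secondary amine and two trimethoxyarenes.
- In its place the chosen route offers configurations set by closed-shell steps (Zimmerman–Traxler aldol, chelate-controlled reduction, SN2 inversion) whose outcome does not depend on exo/endo selectivity or on the lifetime of a radical pair.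

Key step: step 6

Remark on the chemistry: 25 is achiral; the chiral intermediates 7, 8, 9 and 15 are racemic and their SMILES show one enantiomer, and 10, 11, 12 and 16–21 are meso or achiral.

## Route

Step 1
Reactants: 1 3',4',5'-trimethoxyacetophenone; 2 benzyl chloromethyl ether
Product: 4 3-(benzyloxy)-1-(3,4,5-trimethoxyphenyl)propan-1-one, via lithium enolate 3 (not isolated)
Conditions: LiN(iPr)2, THF, −78 °C; then 2, −78 → −40 °C
Reagents that add atoms: none
Why: Enolate alkylation: the kinetic lithium enolate 3 has only one enolisable side, and the oxocarbenium-like chloromethyl ether should alkylate at carbon at −78 °C faster than the product ketone exchanges a proton with 3, which keeps double alkylation and β-elimination of benzyl alcohol low.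

Step 2
Reactants: 4 3-(benzyloxy)-1-(3,4,5-trimethoxyphenyl)propan-1-one; 5 3,4,5-trimethoxybenzaldehyde
Product: 8 syn-2-[(benzyloxy)methyl]-3-hydroxy-1,3-bis(3,4,5-trimethoxyphenyl)propan-1-one (racemic), via Z-dibutylboron enolate 6 (not isolated), via dibutylboron aldolate 7 (not isolated)
Conditions: Bu2BOTf, iPr2NEt, CH2Cl2, −78 → 0 °C; 5, −78 → 0 °C; then pH 7 buffer, MeOH, H2O2, 0 °C
Reagents that add atoms: none
Why: Boron-mediated aldol reaction: Bu2BOTf with iPr2NEt should give the Z-enolate 6 of the aryl ketone, and the chair Zimmerman–Traxler transition state with the aldehyde aryl group equatorial leads to the syn aldolate 7, which sets the two new stereocentres relative to each other. The covalent boron enolate should not expel the β-benzyloxy group at low temperature, and the buffered oxidative work-up avoids retro-aldol cleavage.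

Step 3
Reactants: 8 syn-2-[(benzyloxy)methyl]-3-hydroxy-1,3-bis(3,4,5-trimethoxyphenyl)propan-1-one
Product: 10 meso syn,syn-2-[(benzyloxy)methyl]-1,3-bis(3,4,5-trimethoxyphenyl)propane-1,3-diol, via diethylboron chelate 9 (not isolated)
Conditions: Et2BOMe, THF/MeOH (4:1), −78 °C; NaBH4, −78 °C; then pH 7 buffer, H2O2, 0 °C → rt
Reagents that add atoms: none
Why: Narasaka–Prasad reduction: Et2BOMe ties ketone and hydroxyl into the six-membered chelate 9, and NaBH4 attacks the activated carbonyl axially on the half-chair that keeps the carbinol aryl group pseudo-equatorial, anti to the pseudo-axial benzyloxymethyl group, which gives the 1,3-syn diol. With the syn aldol as substrate this is the meso syn,syn triad.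

Step 4
Reactants: 10 meso syn,syn-2-[(benzyloxy)methyl]-1,3-bis(3,4,5-trimethoxyphenyl)propane-1,3-diol
Product: 11 5-[(benzyloxy)methyl]-4,6-bis(3,4,5-trimethoxyphenyl)-1,3,2-dioxathiane 2-oxide (all-cis at carbon; either configuration at sulfur)
Conditions: SOCl2, Et3N, CH2Cl2, −20 → 0 °C
Reagents that add atoms: thionyl chloride, O=S(Cl)Cl
Why: Cyclic sulfite formation from a 1,3-diol; the amine takes up HCl so that the benzylic chlorosulfite closes onto the second hydroxyl instead of ionising to a chloride, and since no C–O bond is broken the all-syn configuration is kept. The two sulfur epimers converge in step 5.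

Step 5
Reactants: 11 5-[(benzyloxy)methyl]-4,6-bis(3,4,5-trimethoxyphenyl)-1,3,2-dioxathiane 2-oxide
Product: 12 all-cis 5-[(benzyloxy)methyl]-4,6-bis(3,4,5-trimethoxyphenyl)-1,3,2-dioxathiane 2,2-dioxide
Conditions: RuCl3 hydrate (1 mol %), NaIO4, MeCN/CH2Cl2/H2O, 0 °C, short reaction time
Reagents that add atoms: sodium periodate, [Na+].[O-]I(=O)(=O)=O
Why: Ruthenium-catalysed oxidation of a cyclic sulfite to the cyclic sulfate by RuO4 formed in situ from RuCl3 and NaIO4; oxidation at sulfur is much faster than attack on the benzyl ether or the trimethoxyphenyl rings, so low loading, 0 °C and short contact should keep these intact. The product is prone to ionisation and is used at once.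

Step 6
Reactants: 12 all-cis 5-[(benzyloxy)methyl]-4,6-bis(3,4,5-trimethoxyphenyl)-1,3,2-dioxathiane 2,2-dioxide; 13 dimethyl malonate
Product: 16 dimethyl 3-[(benzyloxy)methyl]-2,4-bis(3,4,5-trimethoxyphenyl)cyclobutane-1,1-dicarboxylate (aryl groups cis; benzyloxymethyl trans to both), via sodium dimethyl malonate 14 (not isolated), via ring-opened sodium alkyl sulfate 15 (not isolated)
Conditions: NaH (2.2 equiv), DME, 0 °C → rt; then 80 °C
Reagents that add atoms: none
Why: Sodium dimethyl malonate 14 attacks one benzylic carbon of the meso cyclic sulfate 12 by SN2 with inversion (the two carbons are mirror-related, so there is no regiochemical question) and gives the alkyl sulfate 15; the second equivalent of NaH regenerates the malonate carbanion, which displaces the sulfate monoester at the other benzylic carbon, again with inversion. The closest known reaction type is the double alkylation of malonates with cyclic sulfates of 1,2- and 1,3-diols or with 1,3-dihalides to cyclopropane- and cyclobutane-1,1-diesters; here both electrophilic carbons are secondary and benzylic. The ring closes in the 4-exo-tet mode. The two benzylic stereocentres of 16 are fixed by the configuration of the carbinol carbons of 12 through this stereospecific double inversion: aryl and benzyloxymethyl groups are cis in the six-membered sulfate ring and therefore trans in the four-membered ring, while the aryl groups stay cis to each other; the malonate carbon is not yet a stereocentre. The step needs substitution to win over E2 elimination, SN1 ionisation and O-alkylation of the malonate to a six-membered ketene acetal. Elimination is held back because the only β-hydrogen sits on a carbon bearing an ether and not a carbonyl, and because the malonate is a soft, weakly basic nucleophile. Ionisation is slowed by the two meta methoxy groups, which withdraw inductively and twist the para methoxy group out of conjugation, while the benzylic position still accelerates the SN2 transition state. In 16 all three ring substituents can sit pseudo-equatorial on the puckered ring, so the closure does not work against strain between substituents.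

Step 7
Reactants: 16 dimethyl 3-[(benzyloxy)methyl]-2,4-bis(3,4,5-trimethoxyphenyl)cyclobutane-1,1-dicarboxylate
Product: 17 methyl 3-[(benzyloxy)methyl]-2,4-bis(3,4,5-trimethoxyphenyl)cyclobutane-1-carboxylate (mixture of C1 epimers)
Conditions: LiCl, H2O, DMSO, 150 °C
Reagents that add atoms: none
Why: Krapcho dealkoxycarbonylation: chloride demethylates one ester by SN2 at the unhindered O-methyl carbon, the carboxylate loses CO2 and water protonates the ester enolate, so the crowded ring carbon is not attacked. C1 becomes a stereocentre here and is formed as an epimer mixture that step 8 corrects.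

Step 8
Reactants: 17 methyl 3-[(benzyloxy)methyl]-2,4-bis(3,4,5-trimethoxyphenyl)cyclobutane-1-carboxylate (epimer mixture)
Product: 19 3-[(benzyloxy)methyl]-2,4-bis(3,4,5-trimethoxyphenyl)cyclobutane-1-carboxylic acid (carboxyl trans to both aryl groups; cis to the benzyloxymethyl group), via equilibrated methyl ester 18 (not isolated)
Conditions: NaOMe (0.3 equiv), MeOH, 65 °C; then aq NaOH, 65 °C; aq HCl work-up
Reagents that add atoms: sodium hydroxide, [Na+].[OH-]
Why: Epimerisation through the ester enolate followed by saponification: the epimer with the ester cis to both flanking aryl groups has three contiguous cis substituents, so the equilibrium should lie far on the side of 18, with the ester trans to both aryl groups. C1 is thus set under thermodynamic control before hydroxide fixes it as the carboxylate.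

Step 9
Reactants: 19 3-[(benzyloxy)methyl]-2,4-bis(3,4,5-trimethoxyphenyl)cyclobutane-1-carboxylic acid
Product: 20 3-(hydroxymethyl)-2,4-bis(3,4,5-trimethoxyphenyl)cyclobutane-1-carboxylic acid (configuration unchanged)
Conditions: H2 (1 atm), 10% Pd/C, MeOH/EtOAc, rt
Reagents that add atoms: none
Why: Hydrogenolysis of the benzyl ether over palladium on carbon; the trimethoxyphenyl rings, the carboxylic acid and the aryl-substituted cyclobutane should not be reduced at 1 atm, and the lactam alkenes are not yet present.

Step 10
Reactants: 20 3-(hydroxymethyl)-2,4-bis(3,4,5-trimethoxyphenyl)cyclobutane-1-carboxylic acid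
Product: 21 all-trans 2,4-bis(3,4,5-trimethoxyphenyl)cyclobutane-1,3-dicarboxylic acid
Conditions: TEMPO (cat.), PhI(OAc)2, MeCN/H2O (1:1), rt
Reagents that add atoms: water, O
Why: TEMPO-catalysed oxidation with PhI(OAc)2 in aqueous acetonitrile takes the primary alcohol through the aldehyde hydrate to the acid without touching the methoxyarenes. The C3 substituent is already trans to both aryl groups, so enolisation of the intermediate aldehyde cannot lead to a more stable epimer.

Step 11
Reactants: 21 all-trans 2,4-bis(3,4,5-trimethoxyphenyl)cyclobutane-1,3-dicarboxylic acid; 22 5,6-dihydropyridin-2(1H)-one (2 equiv)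
Product: 25 1,1'-{[2,4-bis(3,4,5-trimethoxyphenyl)cyclobutane-1,3-diyl]dicarbonyl}bis(5,6-dihydropyridin-2(1H)-one) (all-trans; target), via bis(acid chloride) 23 (not isolated), via lithium lactamate 24 (not isolated)
Conditions: (COCl)2, cat. DMF, CH2Cl2, 0 °C → rt, evaporate; separately 22 (2.2 equiv), n-BuLi (2.1 equiv), THF, −78 °C; then 23 in THF, −78 → −40 °C
Reagents that add atoms: 5,6-dihydropyridin-2(1H)-one (the second equivalent of 22), O=C1NCCC=C1
Why: Acid chloride formation followed by twofold N-acylation of the lithiated lactam (imide formation), the usual way of joining cinnamoyl-type chlorides to this lactam; each of the two acyl chloride groups of 23 takes up one lactamate 24, so two equivalents of 22 are built into 25, and acylation on nitrogen at −78 °C should be faster than conjugate addition to the product. The all-trans arrangement of 25 is the thermodynamic one, so a transient ketene or enolate at C1 or C3 would return to it.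

## Compound list

1 | 3',4',5'-trimethoxyacetophenone | CC(=O)c1cc(OC)c(OC)c(OC)c1 | starting material
2 | benzyl chloromethyl ether | ClCOCc1ccccc1 | starting material
3 | lithium 1-(3,4,5-trimethoxyphenyl)ethen-1-olate | [Li+].[O-]C(=C)c1cc(OC)c(OC)c(OC)c1 | intermediate (not isolated)
4 | 3-(benzyloxy)-1-(3,4,5-trimethoxyphenyl)propan-1-one | O=C(CCOCc1ccccc1)c1cc(OC)c(OC)c(OC)c1 | intermediate
5 | 3,4,5-trimethoxybenzaldehyde | COc1cc(C=O)cc(OC)c1OC | starting material
6 | (Z)-{[3-(benzyloxy)-1-(3,4,5-trimethoxyphenyl)prop-1-en-1-yl]oxy}dibutylborane | CCCCB(CCCC)O/C(=C\COCc1ccccc1)c1cc(OC)c(OC)c(OC)c1 | intermediate (not isolated)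
7 | dibutylborinate of the syn aldol (racemic) | O=C(c1cc(OC)c(OC)c(OC)c1)[C@@H](COCc1ccccc1)[C@@H](c1cc(OC)c(OC)c(OC)c1)OB(CCCC)CCCC | intermediate (not isolated)
8 | syn-2-[(benzyloxy)methyl]-3-hydroxy-1,3-bis(3,4,5-trimethoxyphenyl)propan-1-one (racemic; benzyloxymethyl and hydroxyl syn in the zigzag chain) | O=C(c1cc(OC)c(OC)c(OC)c1)[C@@H](COCc1ccccc1)[C@@H](c1cc(OC)c(OC)c(OC)c1)O | intermediate
9 | diethylboron chelate of 8 (six-membered O–B–O ring, racemic) | CC[B-]1(CC)[O+]=C(c2cc(OC)c(OC)c(OC)c2)[C@@H](COCc2ccccc2)[C@@H](c2cc(OC)c(OC)c(OC)c2)O1 | intermediate (not isolated)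
10 | meso syn,syn-2-[(benzyloxy)methyl]-1,3-bis(3,4,5-trimethoxyphenyl)propane-1,3-diol (both hydroxyls and the benzyloxymethyl group on one side of the zigzag chain) | O[C@@H](c1cc(OC)c(OC)c(OC)c1)[C@@H](COCc1ccccc1)[C@@H](c1cc(OC)c(OC)c(OC)c1)O | intermediate
11 | 5-[(benzyloxy)methyl]-4,6-bis(3,4,5-trimethoxyphenyl)-1,3,2-dioxathiane 2-oxide (ring substituents all-cis; sulfur epimers) | O=S1O[C@@H](c2cc(OC)c(OC)c(OC)c2)[C@@H](COCc2ccccc2)[C@@H](c2cc(OC)c(OC)c(OC)c2)O1 | intermediate
12 | all-cis 5-[(benzyloxy)methyl]-4,6-bis(3,4,5-trimethoxyphenyl)-1,3,2-dioxathiane 2,2-dioxide | O=S1(=O)O[C@@H](c2cc(OC)c(OC)c(OC)c2)[C@@H](COCc2ccccc2)[C@@H](c2cc(OC)c(OC)c(OC)c2)O1 | intermediate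
13 | dimethyl malonate | COC(=O)CC(=O)OC | starting material
14 | sodium dimethyl malonate | [Na+].COC(=O)[CH-]C(=O)OC | intermediate (not isolated)
15 | sodium 2-[(benzyloxy)methyl]-4-methoxy-3-(methoxycarbonyl)-4-oxo-1,3-bis(3,4,5-trimethoxyphenyl)butyl sulfate (racemic; malonyl-bearing carbon inverted relative to 12) | COC(=O)C(C(=O)OC)[C@H](c1cc(OC)c(OC)c(OC)c1)[C@@H](COCc1ccccc1)[C@@H](c1cc(OC)c(OC)c(OC)c1)OS(=O)(=O)[O-].[Na+] | intermediate (not isolated)
16 | dimethyl 3-[(benzyloxy)methyl]-2,4-bis(3,4,5-trimethoxyphenyl)cyclobutane-1,1-dicarboxylate (aryl groups cis; benzyloxymethyl trans to both) | COc1cc([C@H]2C(C(=O)OC)(C(=O)OC)[C@@H](c3cc(OC)c(OC)c(OC)c3)[C@@H]2COCc2ccccc2)cc(OC)c1OC | intermediate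
17 | methyl 3-[(benzyloxy)methyl]-2,4-bis(3,4,5-trimethoxyphenyl)cyclobutane-1-carboxylate (C1 epimer mixture; C2, C3, C4 as in 16) | COc1cc([C@H]2C(C(=O)OC)[C@@H](c3cc(OC)c(OC)c(OC)c3)[C@@H]2COCc2ccccc2)cc(OC)c1OC | intermediate
18 | methyl 3-[(benzyloxy)methyl]-2,4-bis(3,4,5-trimethoxyphenyl)cyclobutane-1-carboxylate (ester trans to both aryl groups; all neighbours trans) | COc1cc([C@H]2[C@H](C(=O)OC)[C@@H](c3cc(OC)c(OC)c(OC)c3)[C@@H]2COCc2ccccc2)cc(OC)c1OC | intermediate (not isolated)
19 | 3-[(benzyloxy)methyl]-2,4-bis(3,4,5-trimethoxyphenyl)cyclobutane-1-carboxylic acid (all neighbours trans) | COc1cc([C@H]2[C@H](C(=O)O)[C@@H](c3cc(OC)c(OC)c(OC)c3)[C@@H]2COCc2ccccc2)cc(OC)c1OC | intermediate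
20 | 3-(hydroxymethyl)-2,4-bis(3,4,5-trimethoxyphenyl)cyclobutane-1-carboxylic acid (all neighbours trans) | COc1cc([C@H]2[C@H](C(=O)O)[C@@H](c3cc(OC)c(OC)c(OC)c3)[C@@H]2CO)cc(OC)c1OC | intermediate
21 | all-trans 2,4-bis(3,4,5-trimethoxyphenyl)cyclobutane-1,3-dicarboxylic acid (aryl groups cis to each other; carboxyl groups cis to each other) | COc1cc([C@H]2[C@H](C(=O)O)[C@@H](c3cc(OC)c(OC)c(OC)c3)[C@@H]2C(=O)O)cc(OC)c1OC | intermediate
22 | 5,6-dihydropyridin-2(1H)-one | O=C1NCCC=C1 | starting material
23 | all-trans 2,4-bis(3,4,5-trimethoxyphenyl)cyclobutane-1,3-dicarbonyl dichloride | COc1cc([C@H]2[C@H](C(Cl)=O)[C@@H](c3cc(OC)c(OC)c(OC)c3)[C@@H]2C(Cl)=O)cc(OC)c1OC | intermediate (not isolated)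
24 | N-lithio-5,6-dihydropyridin-2(1H)-one | O=C1C=CCCN1[Li] | intermediate (not isolated)
25 | 1,1'-{[2,4-bis(3,4,5-trimethoxyphenyl)cyclobutane-1,3-diyl]dicarbonyl}bis(5,6-dihydropyridin-2(1H)-one), all-trans | COc1cc([C@H]2[C@H](C(=O)N3CCC=CC3=O)[C@@H](c3cc(OC)c(OC)c(OC)c3)[C@@H]2C(=O)N2CCC=CC2=O)cc(OC)c1OC | target

## Step count and least certain steps

Total: 11 steps. Longest linear sequence: 11 steps (1 → 25); compounds 2, 5, 13 and 22 enter as purchased reagents, 22 in two equivalents.

**Step 6 (key step).** The most likely failure is that the ring closure stalls at the alkyl sulfate 15. A tertiary, flanked malonate carbanion must attack a secondary benzylic carbon in a 4-exo-tet mode against a monoanionic leaving group. On heating, three processes can then take over: elimination to a styrene, ionisation at the benzylic carbon with loss of stereochemical fidelity, or O-alkylation through the enolate oxygen to a six-membered ketene acetal. In the chair of 12 that keeps both aryl groups equatorial, the C–H bond of the central carbon is antiperiplanar to both ring C–O bonds, so elimination is stereoelectronically open already in the first substitution.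
Fallback: it sets out from 12 and changes the 1,1-dinucleophile to methyl cyanoacetate (NaH, DMF, 0 → 60 °C), whose anion is less basic and carries a slim, linear nitrile on the carbon that must become quaternary. This should give methyl 3-[(benzyloxy)methyl]-1-cyano-2,4-bis(3,4,5-trimethoxyphenyl)cyclobutane-1-carboxylate F1. Dealkoxycarbonylation of F1 (LiCl, wet DMSO, 140 °C) would give 3-[(benzyloxy)methyl]-2,4-bis(3,4,5-trimethoxyphenyl)cyclobutane-1-carbonitrile F2 as an epimer mixture. Alkaline hydrolysis (KOH, ethylene glycol/H2O, 150 °C) would give 3-[(benzyloxy)methyl]-2,4-bis(3,4,5-trimethoxyphenyl)cyclobutane-1-carboxylic acid as a C1 epimer mixture F3. Methylation (MeI, K2CO3, DMF) comes back to the route at 17, whose C1 configuration is set in step 8 in any case.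

**Step 1.** Double alkylation, O-alkylation by the hard chloromethyl ether, or proton transfer to the product followed by loss of benzyl alcohol can lower the yield of 4.
Fallback: it sets out from 1, which is converted (Me3SiCl, Et3N, NaI, MeCN) into trimethyl{[1-(3,4,5-trimethoxyphenyl)ethenyl]oxy}silane F4. Lewis-acid-mediated alkylation of F4 with 2 (ZnBr2 cat., CH2Cl2, 0 °C → rt), a Mukaiyama-type alkoxymethylation, comes back at 4. The product of that step is a ketone and not an enolate, so a second alkylation is excluded.

**Step 5.** RuO4 may attack the trimethoxyphenyl rings or the benzylic ether, and the benzylic cyclic sulfate may solvolyse during the aqueous work-up.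
Fallback: it sets out from diol 10 and installs sulfur directly at the hexavalent level under anhydrous, non-oxidising conditions (NaH, 1,1'-sulfonyldiimidazole, THF, −20 → 0 °C). It comes back at 12, and no new compound arises on this way (F0).

**Step 7.** Compound 16 is a donor–acceptor cyclobutane, and chloride at 150 °C may open the ring by attack at a benzylic carbon with the malonate as leaving group; the reaction may also be slow on this crowded diester.
Fallback: it sets out from 16 and uses no nucleophile at high temperature. Monosaponification (KOH, 1 equiv, MeOH/H2O, 50 °C) should give 3-[(benzyloxy)methyl]-1-(methoxycarbonyl)-2,4-bis(3,4,5-trimethoxyphenyl)cyclobutane-1-carboxylic acid F5. Thermal decarboxylation of this malonic half-ester (pyridine or toluene, 110 °C) comes back at 17.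

**Step 11.** The acid chlorides are flanked by two aryl-bearing carbons, so the second acylation may be slow. The basic lactamate may then dehydrochlorinate 23 to a ketene or add in conjugate fashion to enoyl imide already formed.
Fallback: it sets out from 21, which is converted (C6F5OH, EDC·HCl, cat. DMAP, CH2Cl2) into the isolable bis(pentafluorophenyl) all-trans 2,4-bis(3,4,5-trimethoxyphenyl)cyclobutane-1,3-dicarboxylate F6. Reaction of purified F6 with two equivalents of 22 and NaH (THF, 0 °C) comes back at 25. The active ester has no chloride to lose, and the phenoxide set free is not a Michael donor.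

## Further compounds

F1 | step 6 | methyl 3-[(benzyloxy)methyl]-1-cyano-2,4-bis(3,4,5-trimethoxyphenyl)cyclobutane-1-carboxylate (aryl groups cis; benzyloxymethyl trans to both; either C1 epimer) | COc1cc([C@H]2C(C#N)(C(=O)OC)[C@@H](c3cc(OC)c(OC)c(OC)c3)[C@@H]2COCc2ccccc2)cc(OC)c1OC
F2 | step 6 | 3-[(benzyloxy)methyl]-2,4-bis(3,4,5-trimethoxyphenyl)cyclobutane-1-carbonitrile (C1 epimer mixture) | COc1cc([C@H]2C(C#N)[C@@H](c3cc(OC)c(OC)c(OC)c3)[C@@H]2COCc2ccccc2)cc(OC)c1OC
F3 | step 6 | 3-[(benzyloxy)methyl]-2,4-bis(3,4,5-trimethoxyphenyl)cyclobutane-1-carboxylic acid (C1 epimer mixture) | COc1cc([C@H]2C(C(=O)O)[C@@H](c3cc(OC)c(OC)c(OC)c3)[C@@H]2COCc2ccccc2)cc(OC)c1OC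
F4 | step 1 | trimethyl{[1-(3,4,5-trimethoxyphenyl)ethenyl]oxy}silane | C=C(O[Si](C)(C)C)c1cc(OC)c(OC)c(OC)c1
F0 | step 5 | none | none
F5 | step 7 | 3-[(benzyloxy)methyl]-1-(methoxycarbonyl)-2,4-bis(3,4,5-trimethoxyphenyl)cyclobutane-1-carboxylic acid (aryl groups cis; benzyloxymethyl trans to both; either C1 epimer) | COc1cc([C@H]2C(C(=O)O)(C(=O)OC)[C@@H](c3cc(OC)c(OC)c(OC)c3)[C@@H]2COCc2ccccc2)cc(OC)c1OC
F6 | step 11 | bis(pentafluorophenyl) all-trans 2,4-bis(3,4,5-trimethoxyphenyl)cyclobutane-1,3-dicarboxylate | COc1cc([C@H]2[C@H](C(=O)Oc3c(F)c(F)c(F)c(F)c3F)[C@@H](c3cc(OC)c(OC)c(OC)c3)[C@@H]2C(=O)Oc2c(F)c(F)c(F)c(F)c2F)cc(OC)c1OC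
A1 | alternative 1 | methyl 3-(quinolin-8-ylcarbamoyl)-2,4-bis(3,4,5-trimethoxyphenyl)cyclobutane-1-carboxylate (amide cis to both aryl groups; ester trans) | COc1cc([C@H]2[C@@H](C(=O)Nc3cccc4cccnc34)[C@@H](c3cc(OC)c(OC)c(OC)c3)[C@@H]2C(=O)OC)cc(OC)c1OC
A2 | alternative 1 | methyl trans-3-(quinolin-8-ylcarbamoyl)cyclobutane-1-carboxylate | COC(=O)[C@H]1C[C@H](C(=O)Nc2cccc3cccnc23)C1
A3 | alternative 1 | 5-iodo-1,2,3-trimethoxybenzene | COc1cc(I)cc(OC)c1OC
A4 | alternative 2 | dimethyl exo,exo-2,4-bis(3,4,5-trimethoxyphenyl)bicyclo[1.1.0]butane-1,3-dicarboxylate | COC(=O)[C@]12[C@H](c3cc(OC)c(OC)c(OC)c3)[C@@]1(C(=O)OC)[C@@H]2c1cc(OC)c(OC)c(OC)c1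
A5 | alternative 2 | dimethyl 3-(3,4,5-trimethoxyphenyl)cycloprop-1-ene-1,2-dicarboxylate | COC(=O)C1=C(C(=O)OC)C1c1cc(OC)c(OC)c(OC)c1
A6 | alternative 2 | dimethylsulfonium (3,4,5-trimethoxyphenyl)methanide | C[S+](C)[CH-]c1cc(OC)c(OC)c(OC)c1
A7 | alternative 3 | dimethyl all-trans-2,4-bis(3,4,5-trimethoxyphenyl)cyclobutane-1,3-dicarboxylate | COc1cc([C@H]2[C@H](C(=O)OC)[C@@H](c3cc(OC)c(OC)c(OC)c3)[C@@H]2C(=O)OC)cc(OC)c1OC
A8 | alternative 3 | dimethyl 3,5-bis(3,4,5-trimethoxyphenyl)pyrrolidine-2,4-dicarboxylate, exo cycloadduct (C2 ester, C3 aryl and C5 aryl cis; C4 ester trans; racemic) | COC(=O)[C@@H]1N[C@H](c2cc(OC)c(OC)c(OC)c2)[C@@H](C(=O)OC)[C@@H]1c1cc(OC)c(OC)c(OC)c1
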